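(The numbers of this flask are those of an exercise.)

In a one-step world every free monomer would enter a chain. Here the protic impurity takes its share, so the length turns on how the monomer divides.

    2 growing radical → dead chain (k1 = 5 × 10⁸ M⁻¹ s⁻¹)
    free monomer + growing radical → monomer in chains + growing radical, rate k2*[growing radical]*[free monomer] (k2 = 7.51 × 10⁶ M⁻¹ s⁻¹)
    protic impurity + free monomer → quenched substrate (k3 = 188 M⁻¹ s⁻¹)
    free monomer + initiating radical → growing radical + monomer in chains (k4 = 8.01 × 10⁷ M⁻¹ s⁻¹)
    initiator → 2 initiating radical (k5 = 0.00361 s⁻¹)

all flasks: free monomer 0.50 mM; protic impurity 0.250 mM; time 40 s
- birch: initiator 1.2 mol%
- alder: initiator 2.5 mol%

* which of the two ends with the longer chains by the average number of monomer units in a chain (living and dead chains, two that joined counted as one) ("neither" if they lie within 10%) (birch / alder / neither)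
* average number of monomer units in a chain (living and dead chains, two that joined counted as one) at the end, birch
* average number of monomer units in a chain (living and dead chains, two that joined counted as one) at the end, alder

- where a step has two of a species, its rate is k times that concentration squared, and two are used at each turn
- the average divides the monomer in chains by the number of chains, living and dead together; two radicals that join make one chain
- run time (birch): 40 s

We reckon birch by hand, in rates per unit of free monomer. With radical births balancing deaths, growth starts at 0.0494 s⁻¹ and quenching at 0.0470 s⁻¹. At that growth rate a growing radical lives about 0.152 s, far shorter than the run, so the balance is a fair assumption. Dividing one rate by the other cancels free monomer and time. What remains is the split concentration, growth rate over the quenching rate constant, 0.263 mM: the impurity level at which both paths run equally, a selectivity factor of one. While the radical level holds, c(monomer in chains) is the split concentration times the logarithm of charged over remaining c(protic impurity).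

Quenching slows with its impurity, to a third if that much remains, and growth slows to 0.930 of its start as initiator decays. The total rate thus falls to 0.0617 s⁻¹, and its mean over the run leaves about 4.24% of the free monomer. With a third of the impurity left, the paths hold 0.289 mM in chains and account for 91.1% of the charge, close enough for us to commit to it. Each initiator spent gives one chain, 8.07 × 10⁻⁴ mM, so we expect 358 for birch. For alder, with 40.0% of the impurity left, the same reckoning gives 207.

The forecast says birch, with 370 and 203, since “doubling the initiator adds chains much faster than it adds incorporated monomer”.

The simulation gives birch, with 368 and 202. A run that moved the length of birch by 36.8, as a charge of 1.4 mol% of initiator or a time of 46.1 s does, would put the forecast's 370 about that far off. Birch ends with 31% of its impurity. In the split concentration that remainder gives 61.0% of the charge in chains, and the flask holds 59.5%.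

At 2 mol% of initiator the split concentration is 0.339 mM; with 37.5% of the impurity left, that gives a length of 248. The neighbour computes to 243 with 65.5% in chains, still beyond the margin above alder.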